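**Plan**

1. Retrosynthesis: first the O4-benzyl ether is removed. In the isopropyl-arm triketone ring, numbered C1(OH)=C2(benzylic)–C3(=O)–C4Me2–C5(=O)–C6Me2, the two Claisen bonds C2–C3 and C1–C6 are cut. This leads back to an aryl δ-lactone (a 4-isopropyl-dihydrocoumarin) and a metal enolate of methyl 2,2,4-trimethyl-3-oxopentanoate. The same two cuts open the isobutyl-arm ring; then the two aryl–CH bonds (to enals) and the aryl–hexanoyl bond are cut.
2. Forward order: the phloroglucinol ring is bought, then hexanoylated and benzylated at O4. A temporary lactone on O2/C3 is converted into the first triketone ring with the lithium enolate (step 7). A temporary lactone on O6/C5 is converted into the second triketone ring, the last ring closed, with the sodium enolate (step 10). Hydrogenolysis ends the route.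
3. Enabling feature: in each triketone ring C4 and C6 are quaternary (gem-dimethyl). The ring is therefore the folded form of a chain R–CH2–CO–CMe2–CO–CMe2–CO2Me whose only enolisable carbon is the future C2, and one Claisen ring closure is the only outcome. C3–C6 with their four methyls are ring-opened dimethylketene dimer.
4. Stereochemistry: both benzylic centres are set by the same (R)-diarylprolinol silyl ether in iminium-catalysed Friedel–Crafts alkylations of the phenol with (E)-enals. Each centre is β to the carbonyl used later and is not enolisable.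
5. Helpers: each lactone ring serves as tether, phenol mask and acyl activation and is opened in the annulation. The O4-benzyl group fixes which hydroxyl lactonises and is removed at the end.

Key step: step 10

Remark: the lactols 11 and 18 (and the hemiacetal, acetal and carbinol carbons of the fallback compounds) form as mixtures at a carbon that is not a stereocentre of the target, so it is left undefined in the SMILES. The cyclic triketones are drawn in the enol form used for the target.

**Route**

Step 1
Reactants: 1 2,2,4,4-tetramethylcyclobutane-1,3-dione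
Product: 2 methyl 2,2,4-trimethyl-3-oxopentanoate
Conditions: MeOH, NaOMe (5 mol %), reflux
Reagents that add atoms: methanol, CO
Why: Alkoxide-catalysed retro-Claisen ring opening of the non-enolisable cyclobutane-1,3-dione by methanol is the standard entry to this β-keto ester and involves no stereocentre.

Step 2
Reactants: 3 3-methylbutanal; 4 (triphenylphosphoranylidene)acetaldehyde
Product: 5 (E)-5-methylhex-2-enal
Conditions: 3 (excess), PhMe, 80 °C
Reagents that add atoms: none
Why: Wittig olefination with the stabilised formyl ylide should give the (E)-enal, and the excess of 3 limits a second homologation.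

Step 3
Reactants: 6 benzene-1,3,5-triol (phloroglucinol); 7 hexanoyl chloride
Product: 8 1-(2,4,6-trihydroxyphenyl)hexan-1-one
Conditions: AlCl3 (3 equiv), PhNO2, rt to 60 °C; aq. HCl
Reagents that add atoms: none
Why: Friedel–Crafts acylation of phloroglucinol stops after one acyl group because the chelated ketone deactivates the ring.

Step 4
Reactants: 8 1-(2,4,6-trihydroxyphenyl)hexan-1-one
Product: 9 1-[4-(benzyloxy)-2,6-dihydroxyphenyl]hexan-1-one
Conditions: BnBr (1.0 equiv), K2CO3 (1.1 equiv), DMF, 0 °C to rt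
Reagents that add atoms: benzyl bromide, BrCc1ccccc1
Why: Williamson etherification should take place at the 4-OH, the most acidic hydroxyl and the only one not hydrogen-bonded to the ketone, as is usual for 2,4,6-trihydroxyaryl ketones.

Step 5
Reactants: 9 1-[4-(benzyloxy)-2,6-dihydroxyphenyl]hexan-1-one (1.2 equiv); 5 (E)-5-methylhex-2-enal
Product: 11 1-[(4S)-5-(benzyloxy)-2,7-dihydroxy-4-(2-methylpropyl)-3,4-dihydro-2H-chromen-8-yl]hexan-1-one, via hydroxy aldehyde 10 (not isolated)
Conditions: (R)-2-[diphenyl(trimethylsilyloxy)methyl]pyrrolidine (20 mol %), PhCO2H (20 mol %), PhMe, 0 °C to rt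
Reagents that add atoms: none
Why: Iminium-catalysed Friedel–Crafts alkylation (conjugate addition of ring carbon C3 of the phenol to the enal) is followed by lactol formation with the 2-OH, the only free hydroxyl next to C3; in the (E)-iminium ion the diphenyl(silyloxy)methyl group of the (R)-amine covers the Re face at C3 of the enal, so the arene adds to the Si face and the benzylic centre forms as (S).

Step 6
Reactants: 11 1-[(4S)-5-(benzyloxy)-2,7-dihydroxy-4-(2-methylpropyl)-3,4-dihydro-2H-chromen-8-yl]hexan-1-one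
Product: 12 (4S)-5-(benzyloxy)-8-hexanoyl-7-hydroxy-4-(2-methylpropyl)-3,4-dihydro-2H-chromen-2-one
Conditions: Dess–Martin periodinane (1.5 equiv), CH2Cl2, 0 °C to rt
Reagents that add atoms: none
Why: Dess–Martin oxidation of a lactol to the δ-lactone is routine, should spare the chelated ortho-acyl phenol, and does not touch the remote benzylic centre.

Step 7
Reactants: 12 (4S)-5-(benzyloxy)-8-hexanoyl-7-hydroxy-4-(2-methylpropyl)-3,4-dihydro-2H-chromen-2-one; 2 methyl 2,2,4-trimethyl-3-oxopentanoate (3.5 equiv)
Product: 15 1-[4-(benzyloxy)-2,6-dihydroxy-3-[(1R)-1-(2-hydroxy-3,3,5,5-tetramethyl-4,6-dioxocyclohex-1-en-1-yl)-3-methylbutyl]phenyl]hexan-1-one, via lithium enolate 13 (not isolated), via triketo ester 14 (not isolated)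
Conditions: 2, LiN(iPr)2 (3.5 equiv), THF, −78 to 0 °C; 12, −78 °C to rt; aq. HCl
Reagents that add atoms: none
Why: Crossed Claisen acylation of the tetrasubstituted lithium enolate 13 by the aryl lactone of 12 is followed in the same flask by Dieckmann condensation of the only enolisable CH2 of 14 onto the methyl ester, giving the cyclic triketone as its stable enolate; the benzylic centre is β to the reacting carbonyl and is retained (the descriptor changes from S to R only through the priority change).

Step 8
Reactants: 15 1-[4-(benzyloxy)-2,6-dihydroxy-3-[(1R)-1-(2-hydroxy-3,3,5,5-tetramethyl-4,6-dioxocyclohex-1-en-1-yl)-3-methylbutyl]phenyl]hexan-1-one; 16 (E)-4-methylpent-2-enal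
Product: 18 1-[(4R)-5-(benzyloxy)-2,7-dihydroxy-6-[(1R)-1-(2-hydroxy-3,3,5,5-tetramethyl-4,6-dioxocyclohex-1-en-1-yl)-3-methylbutyl]-4-(propan-2-yl)-3,4-dihydro-2H-chromen-8-yl]hexan-1-one, via hydroxy aldehyde 17 (not isolated)
Conditions: (R)-2-[diphenyl(trimethylsilyloxy)methyl]pyrrolidine (20 mol %), CHCl3, rt
Reagents that add atoms: none
Why: A second iminium-catalysed Friedel–Crafts alkylation and lactolisation takes place at C5, the only free ring carbon, with the 6-OH (the triketone enol of 15 serves as the acid co-catalyst); the same (R)-amine again exposes the Si face at C3 of the enal, and the descriptor is (R) here only because isopropyl outranks the CH2 arm.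

Step 9
Reactants: 18 1-[(4R)-5-(benzyloxy)-2,7-dihydroxy-6-[(1R)-1-(2-hydroxy-3,3,5,5-tetramethyl-4,6-dioxocyclohex-1-en-1-yl)-3-methylbutyl]-4-(propan-2-yl)-3,4-dihydro-2H-chromen-8-yl]hexan-1-one
Product: 19 (4R)-5-(benzyloxy)-8-hexanoyl-7-hydroxy-6-[(1R)-1-(2-hydroxy-3,3,5,5-tetramethyl-4,6-dioxocyclohex-1-en-1-yl)-3-methylbutyl]-4-(propan-2-yl)-3,4-dihydro-2H-chromen-2-one
Conditions: Dess–Martin periodinane (2 equiv), CH2Cl2, 0 °C to rt
Reagents that add atoms: none
Why: Dess–Martin oxidation of the lactol to the δ-lactone as in step 6; the chelated phenol and the fully substituted triketone enol should be slower to react than the hemiacetal, and neither stereocentre is at a reacting carbon.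

Step 10
Reactants: 19 (4R)-5-(benzyloxy)-8-hexanoyl-7-hydroxy-6-[(1R)-1-(2-hydroxy-3,3,5,5-tetramethyl-4,6-dioxocyclohex-1-en-1-yl)-3-methylbutyl]-4-(propan-2-yl)-3,4-dihydro-2H-chromen-2-one; 2 methyl 2,2,4-trimethyl-3-oxopentanoate (5 equiv)
Product: 22 1-[4-(benzyloxy)-2,6-dihydroxy-3-[(1R)-1-(2-hydroxy-3,3,5,5-tetramethyl-4,6-dioxocyclohex-1-en-1-yl)-3-methylbutyl]-5-[(1R)-1-(2-hydroxy-3,3,5,5-tetramethyl-4,6-dioxocyclohex-1-en-1-yl)-2-methylpropyl]phenyl]hexan-1-one, via sodium enolate 20 (not isolated), via triketo ester 21 (not isolated)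
Conditions: 2, NaN(SiMe3)2 (5 equiv), THF, −78 to 0 °C; 19, −78 °C to rt; aq. HCl
Reagents that add atoms: none
Why: The sodium enolate 20 is C-acylated at the aryl lactone carbonyl of 19 (crossed Claisen condensation with the aryl oxide of the temporary ring as leaving group, by addition–elimination or through the ketene formed by E1cB opening of the lactone enolate), which gives the open 3,5-dioxo ester chain 21 as its sodium phenoxide. Excess enolate then deprotonates the only enolisable carbon of that chain, the CH2 between the benzylic methine and the new ketone, and this enolate closes the six-membered ring on the methyl ester in a 6-(enolendo)-exo-trig Dieckmann condensation; loss of methoxide and deprotonation of the resulting cyclic 1,3,5-triketone make the sequence irreversible. The closest known reaction type is the open-chain synthesis of syncarpic acid itself, in which the preformed enolate of a 2,2,4-trimethyl-3-oxopentanoate is C-acylated and the resulting 2,2,4,4-tetramethyl-3,5-dioxo ester is cyclised by a sodium base, taken together with the opening of dihydrocoumarins by enolates. Sodium is the counter-ion here because 19 enters as a phenoxide–enolate dianion whose sodium salts should be less tightly aggregated in THF than the lithium salts, because the more ionic enolate is the stronger nucleophile toward the lactone of this fully substituted arene, and because sodium is the counter-ion of the classical Dieckmann closure to tetramethylcyclohexanetriones. No stereocentre is created, because the ring carbon that is joined becomes the sp2 enol carbon; the isopropyl-bearing centre is β to the reacting carbonyl, cannot enolise and is carried over from 19, and the isobutyl-bearing centre is protected from retro-Michael cleavage because its phenol and triketone neighbours are present as anions. The step needs C- over O-acylation and a single site of ring closure: the gem-dimethyl carbons block every other enolisation in the chain, O-acylated or O-cyclised enol esters are themselves acyl donors and return to the pool, only the C-cyclised product is drained as the stabilised enolate, and the acidic phenol and enol of 19 are deprotonated first so that the lactone is the one electrophile left.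

Step 11
Reactants: 22 1-[4-(benzyloxy)-2,6-dihydroxy-3-[(1R)-1-(2-hydroxy-3,3,5,5-tetramethyl-4,6-dioxocyclohex-1-en-1-yl)-3-methylbutyl]-5-[(1R)-1-(2-hydroxy-3,3,5,5-tetramethyl-4,6-dioxocyclohex-1-en-1-yl)-2-methylpropyl]phenyl]hexan-1-one
Product: 23 target
Conditions: H2 (1 atm), 10% Pd/C, EtOAc, rt
Reagents that add atoms: none
Why: Hydrogenolysis of the aryl benzyl ether under neutral conditions should leave the chelated aryl ketone, the tetrasubstituted enols and both benzylic C–C centres untouched.

**Compound list**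

1 | 2,2,4,4-tetramethylcyclobutane-1,3-dione (dimethylketene dimer) | CC1(C)C(=O)C(C)(C)C1=O | starting material
2 | methyl 2,2,4-trimethyl-3-oxopentanoate | COC(=O)C(C)(C)C(=O)C(C)C | intermediate
3 | 3-methylbutanal | CC(C)CC=O | starting material
4 | (triphenylphosphoranylidene)acetaldehyde | O=CC=P(c1ccccc1)(c1ccccc1)c1ccccc1 | starting material
5 | (E)-5-methylhex-2-enal | CC(C)C/C=C/C=O | intermediate
6 | benzene-1,3,5-triol (phloroglucinol) | Oc1cc(O)cc(O)c1 | starting material
7 | hexanoyl chloride | CCCCCC(=O)Cl | starting material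
8 | 1-(2,4,6-trihydroxyphenyl)hexan-1-one | CCCCCC(=O)c1c(O)cc(O)cc1O | intermediate
9 | 1-[4-(benzyloxy)-2,6-dihydroxyphenyl]hexan-1-one | CCCCCC(=O)c1c(O)cc(OCc2ccccc2)cc1O | intermediate
10 | (3S)-3-[6-(benzyloxy)-3-hexanoyl-2,4-dihydroxyphenyl]-5-methylhexanal (open form of 11, formed in the flask) | CCCCCC(=O)c1c(O)c([C@@H](CC(C)C)CC=O)c(OCc2ccccc2)cc1O | intermediate
11 | 1-[(4S)-5-(benzyloxy)-2,7-dihydroxy-4-(2-methylpropyl)-3,4-dihydro-2H-chromen-8-yl]hexan-1-one (lactol, both C2 anomers) | CCCCCC(=O)c1c2OC(O)C[C@H](CC(C)C)c2c(OCc3ccccc3)cc1O | intermediate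
12 | (4S)-5-(benzyloxy)-8-hexanoyl-7-hydroxy-4-(2-methylpropyl)-3,4-dihydro-2H-chromen-2-one | CCCCCC(=O)c1c2OC(=O)C[C@H](CC(C)C)c2c(OCc3ccccc3)cc1O | intermediate
13 | lithium 1-methoxy-2,2,4-trimethyl-1-oxopent-3-en-3-olate (lithium enolate of 2, formed in the flask) | [Li+].[O-]C(=C(C)C)C(C)(C)C(=O)OC | intermediate
14 | methyl (7S)-7-[6-(benzyloxy)-3-hexanoyl-2,4-dihydroxyphenyl]-2,2,4,4,9-pentamethyl-3,5-dioxodecanoate (present as its lithium salt in the flask) | CCCCCC(=O)c1c(O)c([C@@H](CC(C)C)CC(=O)C(C)(C)C(=O)C(C)(C)C(=O)OC)c(OCc2ccccc2)cc1O | intermediate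
15 | 1-[4-(benzyloxy)-2,6-dihydroxy-3-[(1R)-1-(2-hydroxy-3,3,5,5-tetramethyl-4,6-dioxocyclohex-1-en-1-yl)-3-methylbutyl]phenyl]hexan-1-one | CCCCCC(=O)c1c(O)c([C@@H](CC(C)C)C2=C(O)C(C)(C)C(=O)C(C)(C)C2=O)c(OCc2ccccc2)cc1O | intermediate
16 | (E)-4-methylpent-2-enal | CC(C)/C=C/C=O | starting material
17 | (3R)-3-[2-(benzyloxy)-5-hexanoyl-4,6-dihydroxy-3-[(1R)-1-(2-hydroxy-3,3,5,5-tetramethyl-4,6-dioxocyclohex-1-en-1-yl)-3-methylbutyl]phenyl]-4-methylpentanal (open form of 18, formed in the flask) | CCCCCC(=O)c1c(O)c([C@@H](CC(C)C)C2=C(O)C(C)(C)C(=O)C(C)(C)C2=O)c(OCc2ccccc2)c([C@H](CC=O)C(C)C)c1O | intermediate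
18 | 1-[(4R)-5-(benzyloxy)-2,7-dihydroxy-6-[(1R)-1-(2-hydroxy-3,3,5,5-tetramethyl-4,6-dioxocyclohex-1-en-1-yl)-3-methylbutyl]-4-(propan-2-yl)-3,4-dihydro-2H-chromen-8-yl]hexan-1-one (lactol, both C2 anomers) | CCCCCC(=O)c1c(O)c([C@@H](CC(C)C)C2=C(O)C(C)(C)C(=O)C(C)(C)C2=O)c(OCc2ccccc2)c2[C@@H](C(C)C)CC(O)Oc12 | intermediate
19 | (4R)-5-(benzyloxy)-8-hexanoyl-7-hydroxy-6-[(1R)-1-(2-hydroxy-3,3,5,5-tetramethyl-4,6-dioxocyclohex-1-en-1-yl)-3-methylbutyl]-4-(propan-2-yl)-3,4-dihydro-2H-chromen-2-one | CCCCCC(=O)c1c(O)c([C@@H](CC(C)C)C2=C(O)C(C)(C)C(=O)C(C)(C)C2=O)c(OCc2ccccc2)c2[C@@H](C(C)C)CC(=O)Oc12 | intermediate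
20 | sodium 1-methoxy-2,2,4-trimethyl-1-oxopent-3-en-3-olate (sodium enolate of 2, formed in the flask) | [Na+].[O-]C(=C(C)C)C(C)(C)C(=O)OC | intermediate
21 | methyl (7R)-7-[2-(benzyloxy)-5-hexanoyl-4,6-dihydroxy-3-[(1R)-1-(2-hydroxy-3,3,5,5-tetramethyl-4,6-dioxocyclohex-1-en-1-yl)-3-methylbutyl]phenyl]-2,2,4,4,8-pentamethyl-3,5-dioxononanoate (present as its sodium salt in the flask) | CCCCCC(=O)c1c(O)c([C@@H](CC(C)C)C2=C(O)C(C)(C)C(=O)C(C)(C)C2=O)c(OCc2ccccc2)c([C@H](CC(=O)C(C)(C)C(=O)C(C)(C)C(=O)OC)C(C)C)c1O | intermediate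
22 | 1-[4-(benzyloxy)-2,6-dihydroxy-3-[(1R)-1-(2-hydroxy-3,3,5,5-tetramethyl-4,6-dioxocyclohex-1-en-1-yl)-3-methylbutyl]-5-[(1R)-1-(2-hydroxy-3,3,5,5-tetramethyl-4,6-dioxocyclohex-1-en-1-yl)-2-methylpropyl]phenyl]hexan-1-one | CCCCCC(=O)c1c(O)c([C@@H](CC(C)C)C2=C(O)C(C)(C)C(=O)C(C)(C)C2=O)c(OCc2ccccc2)c([C@H](C2=C(O)C(C)(C)C(=O)C(C)(C)C2=O)C(C)C)c1O | intermediate
23 | target | CCCCCC(=O)c1c(O)c([C@@H](CC(C)C)C2=C(O)C(C)(C)C(=O)C(C)(C)C2=O)c(O)c([C@H](C2=C(O)C(C)(C)C(=O)C(C)(C)C2=O)C(C)C)c1O | target

**Step count and risks**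

Total steps: 11. Longest linear sequence: 9 steps (steps 3 to 11, from 6).

Steps most likely to fail:

Step 10. Proton transfer from the lactone CH2 to the hindered enolate may occur without productive collapse, O-acylation may compete, or methoxide may cleave the non-enolisable diketone unit before ring closure. The fallback sets out from 18 and comes back at 22. It joins the chain at the aldehyde oxidation level and then closes the ring separately. Lactol 18, through its open hydroxy-aldehyde form, should undergo aldol addition of excess lithium enolate 13, generated from 2 as in step 7 (THF, −78 °C), to give the β-hydroxy ketone methyl (7R)-7-[2-(benzyloxy)-5-hexanoyl-4,6-dihydroxy-3-[(1R)-1-(2-hydroxy-3,3,5,5-tetramethyl-4,6-dioxocyclohex-1-en-1-yl)-3-methylbutyl]phenyl]-5-hydroxy-2,2,4,4,8-pentamethyl-3-oxononanoate F1. Dess–Martin oxidation of the carbinol should give 21, isolated this time. LiN(SiMe3)2 (THF, −78 to 0 °C) should then close the ring by Dieckmann condensation to 22.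

Step 8. The Friedel–Crafts alkylation may be sluggish at the last free ring carbon, which is hindered and acyl-deactivated; a non-catalysed background addition may erode facial selectivity, and the acidic triketone enol may interfere with iminium turnover. The fallback sets out from 9 and comes back at 18. It runs both enal alkylations on simple phenols and holds the isopropyl arm as an acetal while the first triketone ring is built.
- 9 and 16 under the conditions of step 5 should give the lactol 1-[(4R)-5-(benzyloxy)-2,7-dihydroxy-4-(propan-2-yl)-3,4-dihydro-2H-chromen-8-yl]hexan-1-one F2.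
- MeOH with pyridinium p-toluenesulfonate should convert it into the methyl acetal 1-[(4R)-5-(benzyloxy)-7-hydroxy-2-methoxy-4-(propan-2-yl)-3,4-dihydro-2H-chromen-8-yl]hexan-1-one F3.
- Alkylation and lactolisation with 5 and the same amine at the remaining ring carbon should give the lactol 1-[(4S,6R)-5-(benzyloxy)-2-hydroxy-8-methoxy-4-(2-methylpropyl)-6-(propan-2-yl)-3,4,7,8-tetrahydro-2H,6H-pyrano[3,2-g]chromen-10-yl]hexan-1-one F4.
- Dess–Martin oxidation should give the lactone (4S,6R)-5-(benzyloxy)-10-hexanoyl-8-methoxy-4-(2-methylpropyl)-6-(propan-2-yl)-3,4,7,8-tetrahydro-2H,6H-pyrano[3,2-g]chromen-2-one F5.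
- Annulation with the lithium enolate 13 as in step 7, to which the acetal is inert, should give 1-[(4R)-5-(benzyloxy)-7-hydroxy-6-[(1R)-1-(2-hydroxy-3,3,5,5-tetramethyl-4,6-dioxocyclohex-1-en-1-yl)-3-methylbutyl]-2-methoxy-4-(propan-2-yl)-3,4-dihydro-2H-chromen-8-yl]hexan-1-one F6.
- Aqueous HCl in THF at rt should hydrolyse the acetal to 18.

Step 7. At its first use the tetrasubstituted enolate may fail to C-acylate the lactone, stopping at the tetrahedral adduct or diverting to O-acylation and O-cyclisation. The fallback sets out from 9 and comes back at 15. It brings in the first triketone ring ready-made by conjugate addition. Knoevenagel condensation of purchased syncarpic acid (2,2,4,4-tetramethylcyclohexane-1,3,5-trione) with 3 (piperidine cat., CH2Cl2) should give 2,2,4,4-tetramethyl-6-(3-methylbutylidene)cyclohexane-1,3,5-trione F7. Friedel–Crafts-type Michael addition of 9 to it under a quinine-derived bifunctional squaramide (10 mol %, CH2Cl2, −20 °C) should give 15. The sense and level of induction would have to be established, with the pseudo-enantiomeric quinidine-derived catalyst or separation on a chiral stationary phase as recourse.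

**Further compounds**

F1 | step 10 | methyl (7R)-7-[2-(benzyloxy)-5-hexanoyl-4,6-dihydroxy-3-[(1R)-1-(2-hydroxy-3,3,5,5-tetramethyl-4,6-dioxocyclohex-1-en-1-yl)-3-methylbutyl]phenyl]-5-hydroxy-2,2,4,4,8-pentamethyl-3-oxononanoate | CCCCCC(=O)c1c(O)c([C@@H](CC(C)C)C2=C(O)C(C)(C)C(=O)C(C)(C)C2=O)c(OCc2ccccc2)c([C@H](CC(O)C(C)(C)C(=O)C(C)(C)C(=O)OC)C(C)C)c1O
F2 | step 8 | 1-[(4R)-5-(benzyloxy)-2,7-dihydroxy-4-(propan-2-yl)-3,4-dihydro-2H-chromen-8-yl]hexan-1-one | CCCCCC(=O)c1c(O)cc(OCc2ccccc2)c2[C@@H](C(C)C)CC(O)Oc12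
F3 | step 8 | 1-[(4R)-5-(benzyloxy)-7-hydroxy-2-methoxy-4-(propan-2-yl)-3,4-dihydro-2H-chromen-8-yl]hexan-1-one | CCCCCC(=O)c1c(O)cc(OCc2ccccc2)c2[C@@H](C(C)C)CC(OC)Oc12
F4 | step 8 | 1-[(4S,6R)-5-(benzyloxy)-2-hydroxy-8-methoxy-4-(2-methylpropyl)-6-(propan-2-yl)-3,4,7,8-tetrahydro-2H,6H-pyrano[3,2-g]chromen-10-yl]hexan-1-one | CCCCCC(=O)c1c2OC(O)C[C@H](CC(C)C)c2c(OCc2ccccc2)c2[C@@H](C(C)C)CC(OC)Oc12
F5 | step 8 | (4S,6R)-5-(benzyloxy)-10-hexanoyl-8-methoxy-4-(2-methylpropyl)-6-(propan-2-yl)-3,4,7,8-tetrahydro-2H,6H-pyrano[3,2-g]chromen-2-one | CCCCCC(=O)c1c2OC(=O)C[C@H](CC(C)C)c2c(OCc2ccccc2)c2[C@@H](C(C)C)CC(OC)Oc12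
F6 | step 8 | 1-[(4R)-5-(benzyloxy)-7-hydroxy-6-[(1R)-1-(2-hydroxy-3,3,5,5-tetramethyl-4,6-dioxocyclohex-1-en-1-yl)-3-methylbutyl]-2-methoxy-4-(propan-2-yl)-3,4-dihydro-2H-chromen-8-yl]hexan-1-one | CCCCCC(=O)c1c(O)c([C@@H](CC(C)C)C2=C(O)C(C)(C)C(=O)C(C)(C)C2=O)c(OCc2ccccc2)c2[C@@H](C(C)C)CC(OC)Oc12
F7 | step 7 | 2,2,4,4-tetramethyl-6-(3-methylbutylidene)cyclohexane-1,3,5-trione | CC(C)CC=C1C(=O)C(C)(C)C(=O)C(C)(C)C1=O
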